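(The numbers in the tables are calculated with constants of no real substance; noise was put on by code.)

Charge 0.480 M of J with Z, X and L as on Monday and Tuesday, leave L at 20 mM, and read E on the way up, at 10% of Z and X together.

| setting | Monday's | Tuesday's | flask |
|---|---|---|---|
| Z | 0.80 M | 0.80 M | 0.80 M |
| X | 0.80 M | 0.80 M | 0.80 M |
| J | 0.32 M | 0.72 M | 0.480 M |
| L | 20 mM | 20 mM | 20 mM |
| remark | run made earlier | run made earlier |  |

| Monday's: time / d | Monday's: E / % | Tuesday's: time / d | Tuesday's: E / % |
|---|---|---|---|
| 1.25 | 11.2 | 0.625 | 19.8 |
| 2.50 | 11.0 | 1.04 | 20.9 |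
| 4.00 | 11.3 | 1.67 | 21.0 |
| 5.00 | 11.0 | 3.00 | 21.3 |
| 6.00 | 11.3 | 5.00 | 21.8 |
| 8.00 | 11.5 | 8.00 | 21.4 |

(each reading ± 0.3 percentage points)

1. apparent order in J when 10% of the Z and X together are converted (percent change of the rate of making E for one percent more J charged)
2. factor on the rate of making E when 10% of the Z and X together are converted if L is charged twice over

- L is single-handed; Z and X are mirror images of each other, charged as a racemate, each of them at the stated concentration
- no earlier run changes the charge of L; that part of a forecast is a guess

Both runs stop with Z and J left over: Monday's readings level at 11.2% and Tuesday's at 21.4%. My own reckoning supposes a rate first order in Z, J and L, with L lost at a steady first-order pace. Then ln(z/j), divided by the charge of Z minus the charge of J, grows with the integral of L over time, z and j being the fractions of Z and J left, and it ends at a capacity. Monday gives 1.19 M⁻¹, Tuesday 1.08 M⁻¹, their mean 1.13 M⁻¹. This flask should then stop near 15.7%, above the mark, so the mark lies on the way up.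

At the mark the quantity stands at 0.570 M⁻¹. Over the capacity that makes the used share, the part of L's capacity used by a given conversion, 0.502. Twice the L doubles the capacity and halves this share, giving a factor of 3.01, a guess, since no run varies L. Order in J comes to 2.73.

The forecast reads the plateaus as “strikingly constant, so this is an equilibrium” and gives order 2.4 (1.5 to 2.8) and factor 2 (1.6 to 3.8), the factor as a guess.

    J + L + X → L + D (k = 0.0810 M⁻² h⁻¹)
    J + L → G (k = 0.0441 M⁻¹ h⁻¹)
    J + L + Z → L + E (k = 8.55 M⁻² h⁻¹)
    L → Q (k = 0.136 h⁻¹)

The flask gives order 2.6 and factor 3.02, with the mark reached at 0.192 d. After 4.00 d L stands at 0%, Q at 90.4% and G at 9.65%. The used share at the mark makes a loss constant of 3.64 d⁻¹, while the steps from L to Q and from J + L to G run at 3.3 d⁻¹ and 0.51 d⁻¹ per L, J as charged. Held for Monday's run, that constant reckons 1.06% of L left at 1.25 d, where E already reads 11.2%.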